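Atom labels: oxane numbering O1, C2 (aryl), C3, C4, C5, C6; C7 is the carbinol carbon on C5; C1', C2', C3' are the chain carbons on C3. "Pivalate" means 2,2-dimethylpropanoate.

## The problem

Compound 21 is a 2,3,5-trisubstituted oxane. C2 carries a 4-hydroxyphenyl group, C3 an (E)-3-(4-hydroxyphenyl)allyl chain (C1'H2–C2'H=C3'H–aryl), and C5 a hydroxy(4-hydroxyphenyl)methyl group with carbinol carbon C7. The three ring stereocentres (2R,3S,5R) hold all three substituents on one face, and the fourth centre, C7 (R), lies outside the ring. An all-cis 2,3,5-array cannot be all-equatorial, so equilibration is no help. C5 is 1,3 to C3 and separated from C2 by the ring oxygen, which makes open-chain relay of configuration unreliable, and C7 has only C5 as a neighbour and will need reagent control. The C2–O1 ether and the C7 carbinol are both benzylic and para to a phenol, so acid (and hot base, through quinone methides) can ionise them, and the 4-hydroxystyrene end is sensitive to acid and oxidants; the phenols must therefore travel as electron-poor esters and be released last under mild, non-acidic conditions. The feature that opens the problem is that the cis arms on C3 and C5 end in C2' and C7, an alkene carbon and a carbinol carbon that can both be drawn from carbonyl groups. Joining them by a C7=C2' double bond gives a cyclohexene (C3–C1'–C2'=C7–C5–C4) that shares C3–C4–C5 with the oxane. This is a 3-oxabicyclo[3.3.1]non-6-ene, in which the 3,5-cis relationship is compulsory and whose carbocyclic half is a Diels–Alder product.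

## Retrosynthesis

**Phenol release and the C3'–aryl bond (21 ⇒ 20 ⇒ 18 + 19).** The last operation should only unmask phenols, so 21 is taken back to bis-pivalate 20. In 20 the C3'–aryl bond is cut to alkenyl iodide 18 and 4-hydroxyphenylboronic acid 19. The neighbouring cut, C2'=C3' by a benzylic ylide or sulfone, would need strong base next to sensitive groups and would give E/Z mixtures. The sp2–sp2 coupling transfers a preset E geometry and uses 19 unprotected. The forward reaction must run near room temperature with a mild base.

**C7–H and C2'=C3' (18 ⇒ 17 ⇒ 16).** The C7 carbinol is taken back to aryl ketone 17, and the iodoalkene to the aldehyde of keto-aldehyde 16 by a one-carbon iodomethylenation. The ketone has an alkoxy group on its β-carbon (C6–O1) and an epimerisable α-centre (C5), so it must be reduced before any basic step. The forward olefination must select the aldehyde over the ketone under non-basic conditions, and the reduction must be reagent-controlled.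

**Reconnection of C7 to C2' (16 ⇒ 14).** The two carbonyl carbons of 16 are six atoms apart, so they are joined retrosynthetically into the C7=C2' alkene of bicycle 14 (ozonolysis forward). This turns the 3,5-cis problem into a ring constraint: 14 has three stereocentres but only two are independent. The forward cleavage needs an alkene more reactive to ozone than the two ester-bearing arenes.

**C5–C6, the key cut (14 ⇒ 13).** In 14 the oxane is opened at C5–C6 to the methoxymethyl ether 13 of a cyclohexenyl carbinol. Cutting O1–C6 or O1–C2 instead would build no C–C bond and no stereocentre. Cutting C5–C6 uses the styrene of 13 as the nucleophile toward an O1=C6 oxocarbenium ion and creates C5 under control of C3. Precursor 13 is monocyclic with two stereocentres. The forward reaction must ionise the acetal and not the benzylic C2–O bond, attack through C5, and lose a proton from C2'.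

**Acetal and C2–H (13 ⇒ 12 ⇒ 11).** Removing the methoxymethyl group gives alcohol 12, and C2 is taken back to ketone 11. C3 offers no facial bias, because its two ring arms differ only two atoms out, so C2 must come from a reagent-controlled reduction. Any shortfall shows up as a separable diastereomer, not as lost enantiopurity.

**The cyclohexene (11 ⇒ 4 + 10).** The 1,4-pattern of acyl and aryl groups on the cyclohexene of 11 is the para adduct of 2-aryl diene 10 and aryl vinyl ketone 4, cutting C3–C4 and C1'–C2'. An acrylate or acrolein dienophile would need later acyl-to-aryl-ketone conversions, whereas 4 brings the whole aryl ketone. The forward cycloaddition must set the single stereocentre C3 by catalyst control.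

**The fragments (4 ⇒ 2 ⇒ 1; 10 ⇒ 6 + 7; 6 ⇒ 5).** Enone 4 is the α-methylenation product of 4-acetylphenyl pivalate 2, made from 4'-hydroxyacetophenone 1. Diene 10 comes from cross-coupling of 4-bromophenyl pivalate 6 (from 4-bromophenol 5) with the butadienyl unit of chloroprene 7, through Grignard reagent 8 and organozinc 9. Pivalates are chosen because they withdraw enough electron density to keep the C2–O bond from ionising and to slow ozone attack on the arenes. They resist the organozinc and hydride reagents and leave under mild methanolysis.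

## Roads not taken

**Alternative 1:** two-directional anti-aldol. The cuts are C2–C3 and C5–C7, leading to 1,5-bis[(4R)-4-benzyl-2-oxooxazolidin-3-yl]pentane-1,5-dione A1 and two molecules of 4-(tert-butyldimethylsilyloxy)benzaldehyde A2. The bis(magnesium enolate) of A1 (MgCl2, Et3N, Me3SiCl) would add to A2 at both ends to give the C2-symmetric anti,anti bis-aldol A3, with no ring formed.
- Merits: all four stereocentres are set in one operation by one auxiliary. The target's centres do map onto a C2-symmetric array (C2 with C7, C3 with C5), so either of the two possible ring closures gives the same oxane. In stereochemical economy this is better than the chosen plan, which needs three separate catalyst-controlled events.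
- Weak points: A3 has no ring and the wrong oxidation level at both ends. Both imide carbonyls must be reduced and then told apart. One must become C6 in an etherification that activates a primary alcohol beside two electron-rich, easily ionised benzylic carbinols. The other must be turned from a carboxyl carbon into the C1' methylene and extended through an sp3–sp2 bond to the styryl unit.
- The anti-aldol is best established for propionyl imides. Here the enolate carries a branched chain with a second imide, and the electron-rich aldehyde favours retro-aldol.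
- Comparison: the chosen plan sets against the better stereochemical economy a key step that builds the ring and the 3,5-relationship in one C–C bond formation, from a precursor three steps from the fragments, and an end-game that creates the side chain at the right oxidation level.

**Alternative 2:** inverse-demand oxa-Diels–Alder. The cuts are O1–C2 and C3–C4. Methyl 2-formylacrylate A4 (heterodiene O1=C6–C5=C4), chelated to Cu(OTf)2 and a tert-butyl bis(oxazoline) ligand (divalent copper), would add to (Z)-1-[4-(tert-butyldimethylsilyloxy)phenyl]-4-(tert-butyldimethylsilyloxy)but-1-ene A5 to give the cis-dihydropyran ester A6.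
- Merits: the ring and two stereocentres form convergently in one step, the 2,3-cis relationship comes from alkene geometry, and later hydrogenation of the enol ether of A6 should occur opposite both substituents and complete the all-cis array. If the cycloaddition worked, this would probably be the shortest route, and that is conceded.
- Weak points: A4 polymerises readily and must be generated in the flask. A5 is a plain 1,2-disubstituted styrene, not an enol ether, and the Z isomer is the less reactive one because its aryl group is twisted.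
- The addition would be strongly asynchronous through a silyloxy-stabilised benzylic cation, so bond rotation could leak cis into trans, and the Lewis acid could isomerise A5 to the E-alkene.
- C7 would still have to be made from the ester through an aryl ketone, so the late ketone reduction is not avoided.
- Comparison: the chosen plan has a key step whose regiochemistry and stereochemistry are fixed by ring geometry and not by a catalyst–substrate match that has no close precedent.

**Alternative 3:** ring-closing metathesis then hydrogenation. The cut is C3=C4. The acyclic ether A7, with a 1,1-disubstituted alkene at C3 and a vinyl group on C5, would be closed by the second-generation Grubbs catalyst. The same ruthenium under H2 would then reduce the ring alkene opposite the C2 aryl group to the all-cis oxane A8.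
- Merits: A8 holds all four stereocentres, C7 included, and is only a desilylation, an oxidation, an olefination and a deprotection from 21. The C2 and C5 substituents direct hydrogen to the same face. C7 would be set early by open-chain chemistry, which is better than the chosen plan's late reduction of a hindered ketone.
- Weak points: A7 already contains three stereocentres (C2, C5, C7) that need separate asymmetric steps. Its ether bond joins an electron-rich, benzylic and allylic secondary carbinol to a β-branched primary carbon, an alkylation prone to ionisation and elimination.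
- Once the ring has closed, C2–O1 is both benzylic and allylic. Ruthenium hydrides can move the alkene into conjugation with the aryl group, which erases C2, or cause hydrogenolysis, and the flanked trisubstituted alkene is slow to reduce.
- Comparison: the chosen plan sets against the earlier control of C7 a key-step precursor made in three steps from two simple fragments, and a ring closure in which no benzylic–allylic ether is exposed to a metal hydride.

Key step: step 8

Assumption 1: an aryl vinyl ketone is taken to bind the (R)-oxazaborolidinium ion as acrylate esters and simple enones do, so the (R) catalyst should give the (1S) adduct 11; if the sense were opposite, the (S) catalyst would be used with no other change.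

Assumption 2: in both oxazaborolidine reductions the aryl group is taken to act as the larger ketone substituent, as in acetophenone; the catalyst enantiomer that gives the (R) carbinol, 12 or 18, is chosen by trial in each case.

## Route

Step 1
Reactants: 1 4'-hydroxyacetophenone
Product: 2 4-acetylphenyl pivalate
Conditions: t-BuCOCl, Et3N, 4-(dimethylamino)pyridine (cat.), CH2Cl2, 0 °C → rt
Reagents that add atoms: pivaloyl chloride, CC(C)(C)C(=O)Cl
Why: Acylation of the phenol under nucleophilic catalysis; the pivalate lowers the donor strength of the ring and is hindered enough to survive the later organozinc, hydride and Lewis acid steps.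

Step 2
Reactants: 2 4-acetylphenyl pivalate
Product: 4 4-acryloylphenyl pivalate, via Mannich base 3 (not isolated)
Conditions: (CH2O)n, i-Pr2NH·CF3CO2H (1 equiv), CF3CO2H (10 mol %), THF, reflux
Reagents that add atoms: paraformaldehyde (as formaldehyde), C=O
Why: Mannich-type α-methylenation: the enol of 2 adds to the iminium ion formed from formaldehyde and the ammonium salt to give 3, which loses the amine on heating to give the enone; the mildly acidic medium leaves the pivalate alone, and 4 is used at once because aryl vinyl ketones polymerise.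

Step 3
Reactants: 5 4-bromophenol
Product: 6 4-bromophenyl pivalate
Conditions: t-BuCOCl, Et3N, 4-(dimethylamino)pyridine (cat.), CH2Cl2, 0 °C → rt
Reagents that add atoms: pivaloyl chloride, CC(C)(C)C(=O)Cl
Why: Acylation of the phenol as in step 1; the ester is introduced before the coupling so that no free 4-hydroxyphenyl diene, which would polymerise, ever has to be handled.

Step 4
Reactants: 7 chloroprene, 6 4-bromophenyl pivalate
Product: 10 4-(buta-1,3-dien-2-yl)phenyl pivalate, via buta-1,3-dien-2-ylmagnesium chloride 8 (not isolated), via buta-1,3-dien-2-ylzinc chloride 9 (not isolated)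
Conditions: Mg, BrCH2CH2Br (cat.), ZnCl2 (cat.), THF, reflux; ZnCl2 (1.1 equiv), 0 °C; then 6, Pd(PPh3)4 (3 mol %), THF, rt → 50 °C
Reagents that add atoms: none
Why: Grignard formation from the vinylic chloride, transmetalation to zinc and Negishi coupling; the organozinc is used because, unlike the Grignard reagent, it does not attack the aryl ester, and Pd(PPh3)4 (zerovalent palladium) inserts into the C–Br bond but not into the ester C–O bond.

Step 5
Reactants: 4 4-acryloylphenyl pivalate, 10 4-(buta-1,3-dien-2-yl)phenyl pivalate
Product: 11 (S)-[4-(4-pivaloyloxyphenyl)cyclohex-3-en-1-yl](4-pivaloyloxyphenyl)methanone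
Conditions: (R)-1-(2-methylphenyl)-3,3-diphenyltetrahydro-1H,3H-pyrrolo[1,2-c][1,3,2]oxazaborole (20 mol %), Tf2NH (16 mol %), CH2Cl2, −78 → −40 °C
Reagents that add atoms: none
Why: Diels–Alder reaction catalysed by a chiral oxazaborolidinium ion: the ketone oxygen binds boron anti to the aryl group, one face of the s-trans enone is screened by the catalyst, and the 2-aryl diene adds with para orientation (diene C1 to the enone β-carbon); this sets C3 as S (Assumption 1).

Step 6
Reactants: 11 (S)-[4-(4-pivaloyloxyphenyl)cyclohex-3-en-1-yl](4-pivaloyloxyphenyl)methanone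
Product: 12 (R)-(4-pivaloyloxyphenyl)[(1S)-4-(4-pivaloyloxyphenyl)cyclohex-3-en-1-yl]methanol
Conditions: 1-methyl-3,3-diphenyltetrahydro-1H,3H-pyrrolo[1,2-c][1,3,2]oxazaborole (0.5 equiv; whichever enantiomer delivers 12), catecholborane, toluene, −78 → −40 °C; pH 7 buffer
Reagents that add atoms: none
Why: Corey–Bakshi–Shibata reduction: with the aryl group as the large substituent, the chosen catalyst enantiomer should deliver hydride to the face that gives the (R) carbinol, setting C2 by reagent control because C3 exerts no useful bias; catecholborane does not hydroborate the styrene at this temperature, and any C2 epimer is a separable diastereomer.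

Step 7
Reactants: 12 (R)-(4-pivaloyloxyphenyl)[(1S)-4-(4-pivaloyloxyphenyl)cyclohex-3-en-1-yl]methanol
Product: 13 4-[(R)-(methoxymethoxy)[(1S)-4-(4-pivaloyloxyphenyl)cyclohex-3-en-1-yl]methyl]phenyl pivalate
Conditions: CH2(OMe)2, AcCl, ZnBr2 (0.01 mol %), toluene, rt; then 12, i-Pr2NEt, 0 °C → rt
Reagents that add atoms: chloromethyl methyl ether, COCCl (made in the flask from dimethoxymethane, COCOC, and acetyl chloride)
Why: O-Alkylation of the carbinol by the chloromethyl ether formed through acetal–acyl chloride exchange; the amine base keeps the medium non-acidic, so neither the styrene nor the benzylic C–O bond is disturbed and no stereocentre is touched.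

Step 8
Reactants: 13 4-[(R)-(methoxymethoxy)[(1S)-4-(4-pivaloyloxyphenyl)cyclohex-3-en-1-yl]methyl]phenyl pivalate
Product: 14 (1S,2R,5S)-2,6-bis(4-pivaloyloxyphenyl)-3-oxabicyclo[3.3.1]non-6-ene
Conditions: Me3SiOTf (1.5 equiv), 2,6-di-tert-butyl-4-methylpyridine (2 equiv), CH2Cl2 (0.01 M), −78 → −30 °C
Reagents that add atoms: none
Why: Me3SiOTf silylates the terminal methoxy oxygen of 13 and MeOSiMe3 leaves, giving the O1=C6 oxocarbenium ion on the C2 oxygen. With the side chain axial on the cyclohexene half-chair the cationic carbon lies over C5, and the trisubstituted styrene attacks through C5 because only that places the charge on the tertiary, aryl-stabilised C7. The closure is six-membered, exocyclic with respect to the alkene and endocyclic with respect to the oxocarbenium ion, through a chair in which the C2 aryl group is equatorial. C5 is the only new stereocentre and is set by C3, since the one-carbon-bridged bicycle can only form with the new C5–C6 bond cis to the C3–C2 bond. The C7 cation then gives up a proton to the hindered pyridine from C2' alone, because loss from C5 would require a bridgehead double bond. The closest known reaction type is the Prins cyclisation of cyclohex-3-enylmethanols with aldehydes, or of their alkoxymethyl ethers, to 3-oxabicyclo[3.3.1]nonenes. The step needs ionisation of the acetal in preference to the benzylic C2–O bond, which the electron-poor pivaloyloxyphenyl group, the low temperature and the acid scavenger secure, and the bis-homoallylic placement of the oxocarbenium ion excludes an oxonia-Cope path that could scramble C2.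

Step 9
Reactants: 14 (1S,2R,5S)-2,6-bis(4-pivaloyloxyphenyl)-3-oxabicyclo[3.3.1]non-6-ene
Product: 16 4-[(2R,3R,5R)-3-(2-oxoethyl)-5-(4-pivaloyloxybenzoyl)oxan-2-yl]phenyl pivalate, via secondary ozonide 15 (not isolated)
Conditions: O3, CH2Cl2, −78 °C (Sudan Red 7B end point); PPh3, −78 °C → rt; used crude
Reagents that add atoms: ozone, [O-][O+]=O
Why: Ozonolysis with reductive work-up: cycloaddition of ozone to the only alkene, rearrangement to ozonide 15 and reduction by PPh3 reveal the C7 ketone and the C2' aldehyde under neutral conditions; the ester-deactivated arenes react far more slowly than the styrene, and no stereocentre is affected.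

Step 10
Reactants: 16 4-[(2R,3R,5R)-3-(2-oxoethyl)-5-(4-pivaloyloxybenzoyl)oxan-2-yl]phenyl pivalate
Product: 17 4-[(2R,3R,5R)-3-[(E)-3-iodoprop-2-enyl]-5-(4-pivaloyloxybenzoyl)oxan-2-yl]phenyl pivalate
Conditions: CrCl2 (8 equiv), CHI3 (3 equiv), THF–1,4-dioxane (1:6), 0 °C → rt, dark
Reagents that add atoms: iodoform, IC(I)I
Why: Takai olefination: the geminal dichromium species formed from CHI3 and CrCl2 (divalent chromium) adds to the aldehyde much faster than to the aryl ketone and eliminates to the (E)-iodoalkene; the medium is not basic, so C5 and the β-alkoxy ketone are not endangered.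

Step 11
Reactants: 17 4-[(2R,3R,5R)-3-[(E)-3-iodoprop-2-enyl]-5-(4-pivaloyloxybenzoyl)oxan-2-yl]phenyl pivalate
Product: 18 4-[(2R,3R,5R)-5-[(R)-hydroxy(4-pivaloyloxyphenyl)methyl]-3-[(E)-3-iodoprop-2-enyl]oxan-2-yl]phenyl pivalate
Conditions: 1-methyl-3,3-diphenyltetrahydro-1H,3H-pyrrolo[1,2-c][1,3,2]oxazaborole (1.0 equiv; the enantiomer that gives the drawn configuration at C7), catecholborane, toluene, −78 → −40 °C; pH 7 buffer
Reagents that add atoms: none
Why: Corey–Bakshi–Shibata reduction with the aryl group again as the large substituent, in which the chosen catalyst enantiomer should give the (R) carbinol at C7 by reagent control (Assumption 2); the alkenyl iodide and the pivalates are inert to catecholborane at low temperature, and a C7 epimer would be a separable diastereomer.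

Step 12
Reactants: 18 4-[(2R,3R,5R)-5-[(R)-hydroxy(4-pivaloyloxyphenyl)methyl]-3-[(E)-3-iodoprop-2-enyl]oxan-2-yl]phenyl pivalate, 19 4-hydroxyphenylboronic acid
Product: 20 4-[(2R,3S,5R)-5-[(R)-hydroxy(4-pivaloyloxyphenyl)methyl]-3-[(E)-3-(4-hydroxyphenyl)prop-2-enyl]oxan-2-yl]phenyl pivalate
Conditions: PdCl2(dppf) (5 mol %), K3PO4 (3 equiv), THF–H2O (10:1), rt → 40 °C
Reagents that add atoms: none
Why: Suzuki–Miyaura coupling: oxidative addition of the alkenyl iodide to zerovalent palladium, transmetalation and reductive elimination all proceed with retention, so the E geometry is carried into the styrene; the free phenol of 19 and the carbinol need no protection, and any partial loss of pivalate is harmless because the next step removes both.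

Step 13
Reactants: 20 4-[(2R,3S,5R)-5-[(R)-hydroxy(4-pivaloyloxyphenyl)methyl]-3-[(E)-3-(4-hydroxyphenyl)prop-2-enyl]oxan-2-yl]phenyl pivalate
Product: 21 4-[(E)-3-[(2R,3S,5R)-5-[(R)-hydroxy(4-hydroxyphenyl)methyl]-2-(4-hydroxyphenyl)oxan-3-yl]prop-1-enyl]phenol
Conditions: K2CO3 (0.5 equiv), MeOH, 0 °C → rt, argon; aq. NH4Cl
Reagents that add atoms: none
Why: Base-catalysed transesterification: methoxide attacks the aryl ester carbonyls and the phenoxides leave; the conditions are cold, non-acidic and non-oxidising, so the benzylic C–O bonds para to the new phenols and the hydroxystyrene should survive, and the buffered quench avoids acid.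

## Compound list

1 | 4'-hydroxyacetophenone | CC(=O)c1ccc(O)cc1 | starting material
2 | 4-acetylphenyl pivalate | CC(=O)c1ccc(OC(=O)C(C)(C)C)cc1 | intermediate
3 | 4-[3-(diisopropylamino)propanoyl]phenyl pivalate (Mannich base, not isolated) | CC(C)N(C(C)C)CCC(=O)c1ccc(OC(=O)C(C)(C)C)cc1 | intermediate
4 | 4-acryloylphenyl pivalate | C=CC(=O)c1ccc(OC(=O)C(C)(C)C)cc1 | intermediate
5 | 4-bromophenol | Oc1ccc(Br)cc1 | starting material
6 | 4-bromophenyl pivalate | CC(C)(C)C(=O)Oc1ccc(Br)cc1 | intermediate
7 | chloroprene (2-chlorobuta-1,3-diene) | C=CC(Cl)=C | starting material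
8 | buta-1,3-dien-2-ylmagnesium chloride (not isolated) | C=CC(=C)[Mg]Cl | intermediate
9 | buta-1,3-dien-2-ylzinc chloride (not isolated) | C=CC(=C)[Zn]Cl | intermediate
10 | 4-(buta-1,3-dien-2-yl)phenyl pivalate | C=CC(=C)c1ccc(OC(=O)C(C)(C)C)cc1 | intermediate
11 | (S)-[4-(4-pivaloyloxyphenyl)cyclohex-3-en-1-yl](4-pivaloyloxyphenyl)methanone | O=C(c1ccc(OC(=O)C(C)(C)C)cc1)[C@@H]1CC=C(c2ccc(OC(=O)C(C)(C)C)cc2)CC1 | intermediate
12 | (R)-(4-pivaloyloxyphenyl)[(1S)-4-(4-pivaloyloxyphenyl)cyclohex-3-en-1-yl]methanol | O[C@@H](c1ccc(OC(=O)C(C)(C)C)cc1)[C@@H]1CC=C(c2ccc(OC(=O)C(C)(C)C)cc2)CC1 | intermediate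
13 | 4-[(R)-(methoxymethoxy)[(1S)-4-(4-pivaloyloxyphenyl)cyclohex-3-en-1-yl]methyl]phenyl pivalate | COCO[C@@H](c1ccc(OC(=O)C(C)(C)C)cc1)[C@@H]1CC=C(c2ccc(OC(=O)C(C)(C)C)cc2)CC1 | intermediate
14 | (1S,2R,5S)-2,6-bis(4-pivaloyloxyphenyl)-3-oxabicyclo[3.3.1]non-6-ene | C1=C(c3ccc(OC(=O)C(C)(C)C)cc3)[C@@H]2C[C@H](C1)[C@H](c1ccc(OC(=O)C(C)(C)C)cc1)OC2 | intermediate
15 | secondary ozonide (1,2,4-trioxolane across C7 and C2') of 14, new acetal centres undefined (not isolated) | C1(O3)OOC3(c4ccc(OC(=O)C(C)(C)C)cc4)[C@@H]2C[C@H](C1)[C@H](c1ccc(OC(=O)C(C)(C)C)cc1)OC2 | intermediate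
16 | 4-[(2R,3R,5R)-3-(2-oxoethyl)-5-(4-pivaloyloxybenzoyl)oxan-2-yl]phenyl pivalate | O=CC[C@H]1C[C@@H](C(=O)c2ccc(OC(=O)C(C)(C)C)cc2)CO[C@H]1c1ccc(OC(=O)C(C)(C)C)cc1 | intermediate
17 | 4-[(2R,3R,5R)-3-[(E)-3-iodoprop-2-enyl]-5-(4-pivaloyloxybenzoyl)oxan-2-yl]phenyl pivalate | I/C=C/C[C@H]1C[C@@H](C(=O)c2ccc(OC(=O)C(C)(C)C)cc2)CO[C@H]1c1ccc(OC(=O)C(C)(C)C)cc1 | intermediate
18 | 4-[(2R,3R,5R)-5-[(R)-hydroxy(4-pivaloyloxyphenyl)methyl]-3-[(E)-3-iodoprop-2-enyl]oxan-2-yl]phenyl pivalate | I/C=C/C[C@H]1C[C@@H]([C@@H](O)c2ccc(OC(=O)C(C)(C)C)cc2)CO[C@H]1c1ccc(OC(=O)C(C)(C)C)cc1 | intermediate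
19 | 4-hydroxyphenylboronic acid | OB(O)c1ccc(O)cc1 | starting material
20 | 4-[(2R,3S,5R)-5-[(R)-hydroxy(4-pivaloyloxyphenyl)methyl]-3-[(E)-3-(4-hydroxyphenyl)prop-2-enyl]oxan-2-yl]phenyl pivalate | Oc1ccc(/C=C/C[C@H]2C[C@@H]([C@@H](O)c3ccc(OC(=O)C(C)(C)C)cc3)CO[C@H]2c2ccc(OC(=O)C(C)(C)C)cc2)cc1 | intermediate
21 | 4-[(E)-3-[(2R,3S,5R)-5-[(R)-hydroxy(4-hydroxyphenyl)methyl]-2-(4-hydroxyphenyl)oxan-3-yl]prop-1-enyl]phenol | Oc1ccc(/C=C/C[C@H]2C[C@@H]([C@@H](O)c3ccc(O)cc3)CO[C@H]2c2ccc(O)cc2)cc1 | target

## Step count and risks

Total: 13 steps. Longest linear sequence: 11 steps (steps 1, 2 and 5–13 from 1, or steps 3–13 from 5).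

**Step 8 (key step).**
- What may go wrong: the tertiary benzylic cation may not shed its proton cleanly and may instead alkylate a second styrene unit (oligomerisation) or be recaptured. The acetal may also be cleaved in the wrong sense, which returns 12.
- Fallback (sets out from 13, returns at 14): change the way the cation is terminated. TiCl4 in CH2Cl2 at −78 °C ionises the acetal and delivers chloride to C7, giving (1S,2R,5R)-6-chloro-2,6-bis(4-pivaloyloxyphenyl)-3-oxabicyclo[3.3.1]nonane F1. Dehydrochlorination of F1 with DBU in warm toluene, in a separate flask with no Lewis acid present, can only place the double bond at C7=C2' and should give 14.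

**Step 5.**
- What may go wrong: poor facial selectivity, because the aryl ketone may bind the boron catalyst less tightly or in another geometry than the enones and acrylates for which such catalysts are established. Acid-induced oligomerisation of diene 10 is a second risk.
- Fallback (sets out from 4 and 10, returns at 12): replace asymmetric catalysis by a reagent-controlled resolution. Cycloaddition promoted by Me2AlCl (CH2Cl2, −78 °C) gives racemic [4-(4-pivaloyloxyphenyl)cyclohex-3-en-1-yl](4-pivaloyloxyphenyl)methanone F2. Reduction of F2 under the step 6 conditions turns the two enantiomers into 12 and its diastereomer (R)-(4-pivaloyloxyphenyl)[(1R)-4-(4-pivaloyloxyphenyl)cyclohex-3-en-1-yl]methanol F3, which are separable by chromatography. F3 can be recycled by Dess–Martin oxidation to (R)-[4-(4-pivaloyloxyphenyl)cyclohex-3-en-1-yl](4-pivaloyloxyphenyl)methanone F4 and DBU-mediated racemisation at the α-carbon back to F2. This fallback depends on step 6 giving good reagent control.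

**Step 6.**
- What may go wrong: weak reagent control, because aryl and secondary alkyl substituents are of similar bulk, so both carbinol epimers form. Slow hydroboration of the styrene is a lesser risk.
- Fallback (sets out from 11, returns at 12): give up asymmetric induction at C2 and rely on separation and recycling. NaBH4/CeCl3·7H2O in THF–EtOH at −20 °C reduces 11 without control. Compound 12 is separated from its epimer (S)-(4-pivaloyloxyphenyl)[(1S)-4-(4-pivaloyloxyphenyl)cyclohex-3-en-1-yl]methanol F5, and F5 is returned to 11 by Dess–Martin oxidation.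

**Step 10.**
- What may go wrong: intramolecular aldol condensation of the 1,6-keto-aldehyde or opening of the oxane by β-elimination at C5–C6 under the Lewis acidic chromium salts, and erosion of E selectivity.
- Fallback (sets out from 16, returns at 21): build the styrene by cross-metathesis instead of iodo-olefination and coupling.
  - Aldehyde-selective methylenation (CH2I2, Zn, Ti(OiPr)4, THF) gives 4-[(2R,3S,5R)-3-(prop-2-enyl)-5-(4-pivaloyloxybenzoyl)oxan-2-yl]phenyl pivalate F6.
  - Reduction as in step 11 gives 4-[(2R,3S,5R)-5-[(R)-hydroxy(4-pivaloyloxyphenyl)methyl]-3-(prop-2-enyl)oxan-2-yl]phenyl pivalate F7.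
  - Cross-metathesis of F7 with commercial 4-acetoxystyrene (second-generation Grubbs catalyst, CH2Cl2, 40 °C) gives 4-[(E)-3-[(2R,3S,5R)-5-[(R)-hydroxy(4-pivaloyloxyphenyl)methyl]-2-(4-pivaloyloxyphenyl)oxan-3-yl]prop-1-enyl]phenyl acetate F8.
  - Methanolysis of F8 under the step 13 conditions gives 21.

**Step 11.**
- What may go wrong: mismatch between catalyst control and the intrinsic facial bias of the α-branched, β-alkoxy ketone, leading to poor diastereoselectivity at C7.
- Fallback (sets out from 17, returns at 21): correct the wrong epimer by inversion.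
  - The minor product of the reduction of 17, 4-[(2R,3R,5R)-5-[(S)-hydroxy(4-pivaloyloxyphenyl)methyl]-3-[(E)-3-iodoprop-2-enyl]oxan-2-yl]phenyl pivalate F9, is separated.
  - Mitsunobu esterification of F9 (4-nitrobenzoic acid, PPh3, diisopropyl azodicarboxylate, toluene, 0 °C → rt) gives, with inversion at C7, 4-[(2R,3R,5R)-3-[(E)-3-iodoprop-2-enyl]-5-[(R)-(4-nitrobenzoyloxy)(4-pivaloyloxyphenyl)methyl]oxan-2-yl]phenyl pivalate F10.
  - Coupling of F10 with 19 as in step 12 gives 4-[(2R,3S,5R)-3-[(E)-3-(4-hydroxyphenyl)prop-2-enyl]-5-[(R)-(4-nitrobenzoyloxy)(4-pivaloyloxyphenyl)methyl]oxan-2-yl]phenyl pivalate F11.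
  - The step 13 methanolysis removes the nitrobenzoate of F11 together with the pivalates and gives 21.

## Further compounds

F1 | step 8 | (1S,2R,5R)-6-chloro-2,6-bis(4-pivaloyloxyphenyl)-3-oxabicyclo[3.3.1]nonane (C6 configuration undefined) | C1C(Cl)(c3ccc(OC(=O)C(C)(C)C)cc3)[C@@H]2C[C@H](C1)[C@H](c1ccc(OC(=O)C(C)(C)C)cc1)OC2
F2 | step 5 | racemic [4-(4-pivaloyloxyphenyl)cyclohex-3-en-1-yl](4-pivaloyloxyphenyl)methanone | O=C(c1ccc(OC(=O)C(C)(C)C)cc1)C1CC=C(c2ccc(OC(=O)C(C)(C)C)cc2)CC1
F3 | step 5 | (R)-(4-pivaloyloxyphenyl)[(1R)-4-(4-pivaloyloxyphenyl)cyclohex-3-en-1-yl]methanol | O[C@@H](c1ccc(OC(=O)C(C)(C)C)cc1)[C@H]1CC=C(c2ccc(OC(=O)C(C)(C)C)cc2)CC1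
F4 | step 5 | (R)-[4-(4-pivaloyloxyphenyl)cyclohex-3-en-1-yl](4-pivaloyloxyphenyl)methanone | O=C(c1ccc(OC(=O)C(C)(C)C)cc1)[C@H]1CC=C(c2ccc(OC(=O)C(C)(C)C)cc2)CC1
F5 | step 6 | (S)-(4-pivaloyloxyphenyl)[(1S)-4-(4-pivaloyloxyphenyl)cyclohex-3-en-1-yl]methanol | O[C@H](c1ccc(OC(=O)C(C)(C)C)cc1)[C@@H]1CC=C(c2ccc(OC(=O)C(C)(C)C)cc2)CC1
F6 | step 10 | 4-[(2R,3S,5R)-3-(prop-2-enyl)-5-(4-pivaloyloxybenzoyl)oxan-2-yl]phenyl pivalate | C=CC[C@H]1C[C@@H](C(=O)c2ccc(OC(=O)C(C)(C)C)cc2)CO[C@H]1c1ccc(OC(=O)C(C)(C)C)cc1
F7 | step 10 | 4-[(2R,3S,5R)-5-[(R)-hydroxy(4-pivaloyloxyphenyl)methyl]-3-(prop-2-enyl)oxan-2-yl]phenyl pivalate | C=CC[C@H]1C[C@@H]([C@@H](O)c2ccc(OC(=O)C(C)(C)C)cc2)CO[C@H]1c1ccc(OC(=O)C(C)(C)C)cc1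
F8 | step 10 | 4-[(E)-3-[(2R,3S,5R)-5-[(R)-hydroxy(4-pivaloyloxyphenyl)methyl]-2-(4-pivaloyloxyphenyl)oxan-3-yl]prop-1-enyl]phenyl acetate | CC(=O)Oc1ccc(/C=C/C[C@H]2C[C@@H]([C@@H](O)c3ccc(OC(=O)C(C)(C)C)cc3)CO[C@H]2c2ccc(OC(=O)C(C)(C)C)cc2)cc1
F9 | step 11 | 4-[(2R,3R,5R)-5-[(S)-hydroxy(4-pivaloyloxyphenyl)methyl]-3-[(E)-3-iodoprop-2-enyl]oxan-2-yl]phenyl pivalate | I/C=C/C[C@H]1C[C@@H]([C@H](O)c2ccc(OC(=O)C(C)(C)C)cc2)CO[C@H]1c1ccc(OC(=O)C(C)(C)C)cc1
F10 | step 11 | 4-[(2R,3R,5R)-3-[(E)-3-iodoprop-2-enyl]-5-[(R)-(4-nitrobenzoyloxy)(4-pivaloyloxyphenyl)methyl]oxan-2-yl]phenyl pivalate | I/C=C/C[C@H]1C[C@@H]([C@@H](OC(=O)c2ccc(cc2)[N+](=O)[O-])c2ccc(OC(=O)C(C)(C)C)cc2)CO[C@H]1c1ccc(OC(=O)C(C)(C)C)cc1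
F11 | step 11 | 4-[(2R,3S,5R)-3-[(E)-3-(4-hydroxyphenyl)prop-2-enyl]-5-[(R)-(4-nitrobenzoyloxy)(4-pivaloyloxyphenyl)methyl]oxan-2-yl]phenyl pivalate | Oc1ccc(/C=C/C[C@H]2C[C@@H]([C@@H](OC(=O)c3ccc(cc3)[N+](=O)[O-])c3ccc(OC(=O)C(C)(C)C)cc3)CO[C@H]2c2ccc(OC(=O)C(C)(C)C)cc2)cc1
A1 | alternative 1 | 1,5-bis[(4R)-4-benzyl-2-oxooxazolidin-3-yl]pentane-1,5-dione | O=C(CCCC(=O)N1[C@H](Cc2ccccc2)COC1=O)N1[C@H](Cc2ccccc2)COC1=O
A2 | alternative 1 | 4-(tert-butyldimethylsilyloxy)benzaldehyde | O=Cc1ccc(O[Si](C)(C)C(C)(C)C)cc1
A3 | alternative 1 | C2-symmetric anti,anti bis-aldol adduct of A1 with two molecules of A2 | O=C(N1[C@H](Cc2ccccc2)COC1=O)[C@@H](C[C@@H]([C@@H](O)c1ccc(O[Si](C)(C)C(C)(C)C)cc1)C(=O)N1[C@H](Cc2ccccc2)COC1=O)[C@@H](O)c1ccc(O[Si](C)(C)C(C)(C)C)cc1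
A4 | alternative 2 | methyl 2-formylacrylate | COC(=O)C(=C)C=O
A5 | alternative 2 | (Z)-1-[4-(tert-butyldimethylsilyloxy)phenyl]-4-(tert-butyldimethylsilyloxy)but-1-ene | CC(C)(C)[Si](C)(C)OCC/C=C\c1ccc(O[Si](C)(C)C(C)(C)C)cc1
A6 | alternative 2 | methyl cis-(2R,3R)-2-[4-(tert-butyldimethylsilyloxy)phenyl]-3-[2-(tert-butyldimethylsilyloxy)ethyl]-3,4-dihydro-2H-pyran-5-carboxylate | COC(=O)C1=CO[C@@H](c2ccc(O[Si](C)(C)C(C)(C)C)cc2)[C@@H](CCO[Si](C)(C)C(C)(C)C)C1
A7 | alternative 3 | acyclic ether of the C2 carbinol with the C6 carbon, bearing the 1,1-disubstituted alkene at C3 and the vinyl group on C5, all hydroxyl groups as tert-butyldimethylsilyl ethers | C=C(CCO[Si](C)(C)C(C)(C)C)[C@H](c1ccc(O[Si](C)(C)C(C)(C)C)cc1)OC[C@@H](C=C)[C@@H](O[Si](C)(C)C(C)(C)C)c1ccc(O[Si](C)(C)C(C)(C)C)cc1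
A8 | alternative 3 | all-cis (2R,3R,5R)-2-[4-(tert-butyldimethylsilyloxy)phenyl]-3-[2-(tert-butyldimethylsilyloxy)ethyl]-5-[(R)-(tert-butyldimethylsilyloxy)[4-(tert-butyldimethylsilyloxy)phenyl]methyl]oxane | CC(C)(C)[Si](C)(C)OCC[C@H]1C[C@@H]([C@@H](O[Si](C)(C)C(C)(C)C)c2ccc(O[Si](C)(C)C(C)(C)C)cc2)CO[C@H]1c1ccc(O[Si](C)(C)C(C)(C)C)cc1
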